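A small charge of free catalyst turns a racemate mostly into left-handed product, but the share you measure at the end also depends on what happens to that product while it sits hot.

| flask | left-handed substrate | right-handed substrate | reagent | free catalyst | temperature | remark | time |
|---|---|---|---|---|---|---|---|
| Thursday's | 1 M | 1 M | 2.5 M | 0.67 mM | 45 °C | run made earlier |  |
| Tuesday's | 1 M | 1 M | 2.5 M | 1.5 mM | 75 °C | run made earlier |  |
| winter | 1.0 M | 1.0 M | 2.50 M | 1.0 mM | 75 °C |  | 1.0 h |
| dawn | 1.0 M | 1.0 M | 2.50 M | 1.0 mM |  | at 50 °C until 12 min, from then on at 100 °C | 1.0 h |
| summer | 1.0 M | 1.0 M | 2.50 M | 1.0 mM | 100 °C |  | 1.0 h |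
| autumn | 1.0 M | 1.0 M | 2.50 M | 1.0 mM | 50 °C |  | 1.0 h |

Thursday's run (percent of the left-handed substrate and right-handed substrate together charged)

| time / h | left-handed product / % | right-handed product / % | left-handed substrate / % |
|---|---|---|---|
| 0.333 | 5.6 | 0 | 45.3 |
| 0.667 | 9.7 | 0 | 41.4 |
| 1.00 | 13.4 | 0.6 | 37.7 |
| 2.00 | 25.5 | 1.4 | 31.4 |
| 4.00 | 37.3 | 1.2 | 24.5 |

Tuesday's run (percent of the left-handed substrate and right-handed substrate together charged)

| time / min | left-handed product / % | right-handed product / % | left-handed substrate / % |
|---|---|---|---|
| 5.00 | 16.3 | 1.6 | 36.4 |
| 15.0 | 35.7 | 1.1 | 26.4 |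
| 30.0 | 50.2 | 4.4 | 20.3 |
| 40.0 | 55.5 | 6.8 | 17.2 |
| 60.0 | 61.4 | 10.2 | 12.4 |

(readings scatter by 0.5 percentage points)

- free catalyst is single-handed; left-handed substrate and right-handed substrate are mirror images of each other, charged as a racemate, each of them at the stated concentration
- the numbers in the tables scatter by 0.5 percentage points (one standard deviation)
- on the list of suspects stand: reagent + free catalyst + left-handed substrate -> free catalyst + left-handed product; reagent + free catalyst + right-handed substrate -> free catalyst + right-handed product; left-handed substrate <-> right-handed substrate; free catalyst -> spent catalyst; left-handed product <-> right-handed product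

- the best flask by share of left-handed product in all that became left-handed product or right-handed product; "all alike" if 1.5 percentage points covers them all (winter / dawn / summer / autumn / all alike)
- share of left-handed product in all that became left-handed product or right-handed product, winter
- share of left-handed product in all that became left-handed product or right-handed product, dawn
- share of left-handed product in all that became left-handed product or right-handed product, summer
- share of left-handed product in all that became left-handed product or right-handed product, autumn

First, the share when the product is fresh: Thursday's readings up to 1.00 h pool to 98.0%. On Tuesday, though, right-handed product climbs late, from 6.8% to 10.2% between 40.0 min and 60.0 min. If that climb is fed by [left-handed product] − [right-handed product], the scrambling (racemization) constant reads 0.204 h⁻¹ at 75 °C. Thursday's 1.2% after 4.00 h gives a ceiling of 0.0161 h⁻¹ at 45 °C, so the step between those temperatures multiplies the constant by at least 12.7. Spread evenly over the degrees, that gives 1.70 h⁻¹ at 100 °C and 0.0246 h⁻¹ at 50 °C.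

Now divide the time by the half-life of the excess, ln(2)/(2k). Winter holds 0.589 such half-lives; call this the scrambling count. Each count halves the excess over an even split in product already made. Summer counts 4.90, dawn 3.93 and autumn 0.0709, so I expect autumn to be best, its count being lower.

Is one number enough? It ranks the flasks, but the full count holds for product made at the start, while product made at an even pace keeps a different fraction of its excess: the fraction the halving took away, divided by the count and by ln(2). So I reckon each flask both ways, first with all product made early and then at an even pace: winter 81.9% and 89.4%, dawn 53.1% and 66.5%, summer 51.6% and 63.7%, and autumn 95.7% and 96.8%. These are estimates, not limits: the factor 12.7 is only a minimum, so 1.70 h⁻¹ is a floor and 0.0246 h⁻¹ a ceiling, and the readings behind them scatter.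

The forecast names autumn, with 86.5% for winter, 51% for dawn, 50.6% for summer and 96.5% for autumn, and says “both hot flasks end nearly racemic”.

The best flask is autumn, with 86.2% in winter, 52.9% at dawn, 51.6% in summer and 97.0% in autumn.

    reagent + free catalyst + left-handed substrate → free catalyst + left-handed product (k = 1.50 M⁻² s⁻¹, Ea = 59.0 kJ mol⁻¹)
    reagent + free catalyst + right-handed substrate → free catalyst + right-handed product (k = 0.0160 M⁻² s⁻¹, Ea = 47.0 kJ mol⁻¹)
    left-handed substrate ⇌ right-handed substrate (k = 0.0120 s⁻¹, Ea = 90.0 kJ mol⁻¹)
    free catalyst → spent catalyst (k = 4.50 × 10⁻⁴ s⁻¹, Ea = 108 kJ mol⁻¹)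
    left-handed product ⇌ right-handed product (k = 7.90 × 10⁻⁴ s⁻¹, Ea = 109 kJ mol⁻¹)
    (constants at 100 °C)

Take the repeat of summer at 85 °C, with the amounts and the hour held. The same spreading gives 0.476 h⁻¹ and a count of 1.37, lower than summer's 4.90 and higher than winter's 0.589. The reckoning therefore gives 68.6% with all product made early and 81.0% at an even pace. That flask gives 70.5%, with 22.4% of right-handed product at its end.

The runs were computed for an exercise; the scatter is artificial.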